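**Plan**
Locants are those of the name 8-bromo-3-(chloromethyl)-3,9-dihydroxy-7,7-dimethyl-11-methylidenespiro[5.5]undecan-2-one: ring B = C1–C6 (C2 ketone, C3 carbinol), ring A = C6–C11.
Cuts: C–Cl and C3–O (back to a C3-methylidene ketone through its epoxide). Then C9–H, C8–Br and the alkene position at C11 (back to the C10=C11 enone). Then C4–C5 with C2–C5 re-joined, so ring B shrinks to a four-membered ring. Last, cyclobutanone to ketene + C6=CH2, and C6=CH2 to a ketone.
Enabling feature: in ring B the spiro atom C6 carries two CH2 arms (C1, C5) and the carbonyl C2 lies 1,3 to it. Taking out C3–C4 leaves a mirror-symmetric spiro[3.5]nonan-2-one whose two C2–CH2 bonds are strained and enantiotopic.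
Forward: ring A is bought (ketoisophorone). Wittig and dichloroketene [2+2] build the four-membered ring and the C6–C7 quaternary pair. A C3 alkenyl unit is added to C2, then rhodium opens the cyclobutanol and re-closes it as six-membered ring B.
Stereochemistry: C6 comes from the chiral rhodium catalyst (desymmetrisation). C3, C8 and C9 are relayed from C6 by substrate control (epoxidation face, equatorial bromide by equilibration, equatorial hydride attack).

Key step: step 7

Remark: the DTBM-SEGPHOS enantiomer that gives (6S)-10 is chosen by a pilot run, which shows the sense of induction at C6.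

Step 1
Reactants: 1 ketoisophorone (2,6,6-trimethylcyclohex-2-ene-1,4-dione)
Product: 2 7,9,9-trimethyl-1,4-dioxaspiro[4.5]dec-6-en-8-one
Conditions: HOCH2CH2OH (1.1 equiv), p-TsOH (cat.), toluene, Dean–Stark, reflux
Reagents that add atoms: ethylene glycol, OCCO
Why: Acid-catalysed ketalisation with water removal picks the C4 carbonyl of 1, because the other carbonyl is flanked by CMe2 and by the methyl-bearing alkene carbon, and the alkene stays conjugated with the free ketone so it does not shift.

Step 2
Reactants: 2 7,9,9-trimethyl-1,4-dioxaspiro[4.5]dec-6-en-8-one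
Product: 3 7,9,9-trimethyl-8-methylidene-1,4-dioxaspiro[4.5]dec-6-ene
Conditions: Ph3PCH3Br, KOt-Bu, toluene, 90 °C
Reagents that add atoms: methyltriphenylphosphonium bromide, C[P+](c1ccccc1)(c1ccccc1)c1ccccc1.[Br-]
Why: Wittig methylenation; the ketone is hindered but has no acidic α- or γ-hydrogen, so excess ylide can be used hot, conditions known to methylenate ketones next to quaternary carbons.

Step 3
Reactants: 3 7,9,9-trimethyl-8-methylidene-1,4-dioxaspiro[4.5]dec-6-ene
Product: 4 rac-1,1-dichloro-7,7-(ethylenedioxy)-5,9,9-trimethylspiro[3.5]non-5-en-2-one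
Conditions: Cl3CCOCl, Zn–Cu, Et2O/DME, 0 °C to rt
Reagents that add atoms: trichloroacetyl chloride, O=C(Cl)C(Cl)(Cl)Cl
Why: Ketene–alkene [2+2] cycloaddition, in which the ketene carbonyl carbon bonds to the free CH2 terminus of the s-trans diene (charge builds at the tertiary allylic C6) and the CCl2 carbon closes on C6 to create the C6–C7 quaternary pair, while the hindered, ketal-deactivated ring alkene does not compete; the new stereocentre is racemic and is erased in step 4.

Step 4
Reactants: 4 rac-1,1-dichloro-7,7-(ethylenedioxy)-5,9,9-trimethylspiro[3.5]non-5-en-2-one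
Product: 5 7,7-(ethylenedioxy)-5,9,9-trimethylspiro[3.5]non-5-en-2-one (achiral)
Conditions: Zn dust, NH4Cl, MeOH, rt
Reagents that add atoms: none
Why: Zinc reduction of an α,α-dichloroketone through zinc enolates, run near neutral so that the allylic ketal survives; the product has a mirror plane through C2, C6 and ring A, so C6 is now prochiral.

Step 5
Reactants: 6 2,3-dibromoprop-1-ene
Product: 7 2-bromo-3-methoxyprop-1-ene
Conditions: NaOMe, MeOH, 0 °C to rt
Reagents that add atoms: sodium methoxide, C[O-].[Na+]
Why: SN2 displacement of the allylic bromide by methoxide, the vinylic bromide being inert.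

Step 6
Reactants: 7 2-bromo-3-methoxyprop-1-ene; 5 7,7-(ethylenedioxy)-5,9,9-trimethylspiro[3.5]non-5-en-2-one
Product: 9 7,7-(ethylenedioxy)-2-(3-methoxyprop-1-en-2-yl)-5,9,9-trimethylspiro[3.5]non-5-en-2-ol (OH cis to the CMe2 carbon; achiral), via 2-lithio-3-methoxypropene 8 (not isolated)
Conditions: 7, t-BuLi (2 equiv), Et2O, −78 °C; then 5, −78 °C; aq. NH4Cl
Reagents that add atoms: tert-butyllithium, [Li]C(C)(C)C (its lithium stays only in 8)
Why: Bromine–lithium exchange and 1,2-addition to the strained, electrophilic cyclobutanone at a temperature below loss of LiOMe from 8; attack comes from the ring face that carries the flat C(Me)=CH carbon rather than CMe2, which places OH cis to CMe2 (a cis/trans relation only).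

Step 7
Reactants: 9 7,7-(ethylenedioxy)-2-(3-methoxyprop-1-en-2-yl)-5,9,9-trimethylspiro[3.5]non-5-en-2-ol
Product: 10 (6S)-9,9-(ethylenedioxy)-7,7,11-trimethyl-3-methylidenespiro[5.5]undec-10-en-2-one
Conditions: [Rh(OH)(cod)]2 (2.5 mol %), DTBM-SEGPHOS (6 mol %, enantiomer giving the required C6 configuration), 4 Å MS, toluene (0.05 M), 60–80 °C
Reagents that add atoms: none
Why: Proposed new method: ligand exchange gives the rhodium(I) alkoxide of 9, whose strain-driven β-carbon elimination cleaves one of the two enantiotopic C2–CH2 bonds and leaves a neopentyl alkyl-rhodium (no β-hydrogen, C6 being quaternary) tethered to the α-(methoxymethyl) vinyl ketone just unmasked. Intramolecular 1,4-carbometalation onto the unsubstituted vinyl terminus (6-endo-trig; the 5-exo mode would be anti-Michael and would hit the substituted carbon C3) forms C4–C5 and closes ring B, and the rhodium enolate expels the β-methoxide to give the C3 methylidene and Rh–OMe, which the next molecule of 9 exchanges, so no outside base or proton source is needed. The closest known reaction type is the rhodium/diphosphine-catalysed enantioselective ring expansion of prochiral 3,3-disubstituted 1-allenyl- and 1-alkenylcyclobutanols to six-membered ketones, which ends by protonation; β-alkoxide loss from rhodium enolates is known from additions to allylic ethers and Baylis–Hillman-type acceptors, and only the combination is new. The one new stereocentre, C6, is fixed in the β-carbon elimination by the chiral ligand, which has to tell the CMe2 carbon from the flat C(Me)=CH carbon, a larger difference than the substituent pairs that serve in the known cases. The step needs bond selectivity (ring C–C rather than C2–alkenyl, secured by ring strain), endo regioselectivity (secured by enone polarity and the substituent on C3) and survival of the product (sieves bind methanol, dilution and moderate temperature hold back dimerisation, and 10 is used at once).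

Step 8
Reactants: 10 (6S)-9,9-(ethylenedioxy)-7,7,11-trimethyl-3-methylidenespiro[5.5]undec-10-en-2-one
Product: 11 (3R,6S)-9,9-(ethylenedioxy)-7,7,11-trimethylspiro[5.5]undec-10-en-2-one 3-spiro-oxirane (oxirane O on C3 cis to C7)
Conditions: 30 % H2O2, NaOH (cat.), MeOH, 0 °C
Reagents that add atoms: hydrogen peroxide, OO
Why: Weitz–Scheffer nucleophilic epoxidation, which touches only the enone alkene; hydroperoxide adds to the exocyclic CH2 and the ring enolate closes on oxygen along the axial direction of the ring-B chair that keeps C7 equatorial and C11 axial, that is from the face opposite C11, which sets C3 with oxygen cis to C7.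

Step 9
Reactants: 11 (3R,6S)-9,9-(ethylenedioxy)-7,7,11-trimethylspiro[5.5]undec-10-en-2-one 3-spiro-oxirane
Product: 12 (3S,6S)-3-(chloromethyl)-3-hydroxy-7,7,11-trimethylspiro[5.5]undec-10-ene-2,9-dione
Conditions: 2 M aq. HCl, LiCl (sat.), THF, 0 °C to rt
Reagents that add atoms: hydrogen chloride, Cl; water, O
Why: Acid-promoted SN2 opening of the epoxide by chloride at the unhindered CH2 (the tertiary α-keto carbon cannot ionise, so the C3–O bond and its configuration stay), with hydrolysis of the allylic ketal to the conjugated enone by the same acid.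

Step 10
Reactants: 12 (3S,6S)-3-(chloromethyl)-3-hydroxy-7,7,11-trimethylspiro[5.5]undec-10-ene-2,9-dione
Product: 15 (3S,6R,8R)-8-bromo-3-(chloromethyl)-7,7,11-trimethyl-3-(trimethylsilyloxy)spiro[5.5]undec-10-ene-2,9-dione, via bis-silyl dienol ether 13 (not isolated), via axial C8 bromide 14 (not isolated)
Conditions: Me3SiOTf (3 equiv), Et3N (5 equiv), CH2Cl2, −78 to 0 °C; NBS (1.0 equiv), THF, −78 °C; aq. NaHCO3; then DBU (10 mol %), CH2Cl2, 0 °C
Reagents that add atoms: trimethylsilyl triflate, C[Si](C)(C)OS(=O)(=O)C(F)(F)F; N-bromosuccinimide, O=C1CCC(=O)N1Br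
Why: Soft enolisation with silyl triflate/amine (which also caps the tertiary alcohol) converts the more Lewis-basic enone, not the hindered electron-poor C2 ketone, into the cross-conjugated 2-silyloxydiene by loss of a C8 proton, NBS brominates C8 (α′-bromination of an enone), and DBU equilibrates C8 to the equatorial bromide of the ring-A chair in which the C11 methyl lies over the C2 carbonyl, the side of ring B without an axial hydrogen, which is the epimer with Br cis to C1.

Step 11
Reactants: 15 (3S,6R,8R)-8-bromo-3-(chloromethyl)-7,7,11-trimethyl-3-(trimethylsilyloxy)spiro[5.5]undec-10-ene-2,9-dione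
Product: 17 (3S,6R,8R)-8-bromo-3-(chloromethyl)-7,7-dimethyl-11-methylidene-3-(trimethylsilyloxy)spiro[5.5]undecane-2,9-dione, via linear silyl dienol ether 16 (not isolated)
Conditions: Me3SiOTf (1.5 equiv), Et3N (3 equiv), CH2Cl2, 0 °C to rt; then poured into AcOH/THF/H2O, −20 °C
Reagents that add atoms: trimethylsilyl triflate, C[Si](C)(C)OS(=O)(=O)C(F)(F)F (its silyl group stays only in 16)
Why: Deconjugation through a linear dienol ether: C8–H is now neopentyl, shielded and would lead to a strained tetrasubstituted bromo-enol ether, so the amine removes a proton of the C11 methyl group, and kinetic protonation of the 1-silyloxydiene at its α-carbon C10 gives the β,γ-unsaturated ketone with the exocyclic alkene, C8 being untouched and the tertiary silyl ether surviving.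

Step 12
Reactants: 17 (3S,6R,8R)-8-bromo-3-(chloromethyl)-7,7-dimethyl-11-methylidene-3-(trimethylsilyloxy)spiro[5.5]undecane-2,9-dione
Product: 19 (3S,6R,8R,9S)-8-bromo-3-(chloromethyl)-3,9-dihydroxy-7,7-dimethyl-11-methylidenespiro[5.5]undecan-2-one (target), via O-silyl bromohydrin 18 (not isolated)
Conditions: DIBAL-H (1.2 equiv), CH2Cl2, −78 °C; Rochelle salt; then citric acid, MeOH, rt
Reagents that add atoms: none
Why: Diastereoselective hydride reduction of an α-bromoketone: axial attack on C9 is blocked by the axial methyl on C7, so DIBAL-H attacks equatorially and gives the axial alcohol cis to the equatorial bromide, while the C2 ketone is spared because its axial face is covered by C11 and its equatorial face by the axial OSiMe3 on C3; mild acid then removes the silyl group.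

**Compound list**
1 | ketoisophorone (2,6,6-trimethylcyclohex-2-ene-1,4-dione) | CC1=CC(=O)CC(C)(C)C1=O | starting material
2 | 7,9,9-trimethyl-1,4-dioxaspiro[4.5]dec-6-en-8-one | CC1=CC2(OCCO2)CC(C)(C)C1=O | intermediate
3 | 7,9,9-trimethyl-8-methylidene-1,4-dioxaspiro[4.5]dec-6-ene | CC1=CC2(OCCO2)CC(C)(C)C1=C | intermediate
4 | rac-1,1-dichloro-7,7-(ethylenedioxy)-5,9,9-trimethylspiro[3.5]non-5-en-2-one | CC1=CC2(OCCO2)CC(C)(C)C13CC(=O)C3(Cl)Cl | intermediate
5 | 7,7-(ethylenedioxy)-5,9,9-trimethylspiro[3.5]non-5-en-2-one (achiral) | CC1=CC2(OCCO2)CC(C)(C)C13CC(=O)C3 | intermediate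
6 | 2,3-dibromoprop-1-ene | C=C(Br)CBr | starting material
7 | 2-bromo-3-methoxyprop-1-ene | C=C(Br)COC | intermediate
8 | 2-lithio-3-methoxypropene | [Li]C(=C)COC | intermediate
9 | 7,7-(ethylenedioxy)-2-(3-methoxyprop-1-en-2-yl)-5,9,9-trimethylspiro[3.5]non-5-en-2-ol, OH cis to CMe2 | CC1=CC2(OCCO2)CC(C)(C)[C@]13C[C@](O)(C(=C)COC)C3 | intermediate
10 | (6S)-9,9-(ethylenedioxy)-7,7,11-trimethyl-3-methylidenespiro[5.5]undec-10-en-2-one | CC1=CC2(OCCO2)CC(C)(C)[C@@]13CCC(=C)C(=O)C3 | intermediate
11 | (3R,6S)-9,9-(ethylenedioxy)-7,7,11-trimethylspiro[5.5]undec-10-en-2-one 3-spiro-oxirane | CC1=CC2(OCCO2)CC(C)(C)[C@@]13CC[C@@]4(CO4)C(=O)C3 | intermediate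
12 | (3S,6S)-3-(chloromethyl)-3-hydroxy-7,7,11-trimethylspiro[5.5]undec-10-ene-2,9-dione | CC1=CC(=O)CC(C)(C)[C@@]12CC[C@@](O)(CCl)C(=O)C2 | intermediate
13 | (3S,6R)-3-(chloromethyl)-7,7,11-trimethyl-3,9-bis(trimethylsilyloxy)spiro[5.5]undeca-8,10-dien-2-one | CC1=CC(O[Si](C)(C)C)=CC(C)(C)[C@@]12CC[C@@](O[Si](C)(C)C)(CCl)C(=O)C2 | intermediate
14 | (3S,6R,8S)-8-bromo-3-(chloromethyl)-7,7,11-trimethyl-3-(trimethylsilyloxy)spiro[5.5]undec-10-ene-2,9-dione (axial bromide) | CC1=CC(=O)[C@@H](Br)C(C)(C)[C@@]12CC[C@@](O[Si](C)(C)C)(CCl)C(=O)C2 | intermediate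
15 | (3S,6R,8R)-8-bromo-3-(chloromethyl)-7,7,11-trimethyl-3-(trimethylsilyloxy)spiro[5.5]undec-10-ene-2,9-dione (equatorial bromide) | CC1=CC(=O)[C@H](Br)C(C)(C)[C@@]12CC[C@@](O[Si](C)(C)C)(CCl)C(=O)C2 | intermediate
16 | (3S,6R,8R)-8-bromo-3-(chloromethyl)-7,7-dimethyl-11-methylidene-3,9-bis(trimethylsilyloxy)spiro[5.5]undec-9-en-2-one | C=C1C=C(O[Si](C)(C)C)[C@H](Br)C(C)(C)[C@@]12CC[C@@](O[Si](C)(C)C)(CCl)C(=O)C2 | intermediate
17 | (3S,6R,8R)-8-bromo-3-(chloromethyl)-7,7-dimethyl-11-methylidene-3-(trimethylsilyloxy)spiro[5.5]undecane-2,9-dione | C=C1CC(=O)[C@H](Br)C(C)(C)[C@@]12CC[C@@](O[Si](C)(C)C)(CCl)C(=O)C2 | intermediate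
18 | (3S,6R,8R,9S)-8-bromo-3-(chloromethyl)-9-hydroxy-7,7-dimethyl-11-methylidene-3-(trimethylsilyloxy)spiro[5.5]undecan-2-one | C=C1C[C@H](O)[C@H](Br)C(C)(C)[C@@]12CC[C@@](O[Si](C)(C)C)(CCl)C(=O)C2 | intermediate
19 | (3S,6R,8R,9S)-8-bromo-3-(chloromethyl)-3,9-dihydroxy-7,7-dimethyl-11-methylidenespiro[5.5]undecan-2-one | C=C1C[C@H](O)[C@H](Br)C(C)(C)[C@@]12CC[C@@](O)(CCl)C(=O)C2 | target

Total step count: 12. Longest linear sequence: 11 (steps 1–4 and 6–12).

**Steps most likely to fail**

**Step 7.** The alkyl-rhodium may be protonated before it closes the ring. The two enantiotopic bonds may be told apart poorly. The α-methylene ketone may be lost by methanol addition, alkene isomerisation or dimerisation at the reaction temperature. The fallback separates ring expansion from methylenation and uses documented operations only; it sets out from 5 and returns at 10. Vinylmagnesium bromide adds to 5 to give the 2-vinylcyclobutanol F1. The proton-terminated rhodium(I)/chiral diphosphine ring expansion (β-carbon elimination, 6-endo conjugate addition, protonation of the enolate by the next alcohol) gives the plain spiro ketone F2. LDA deprotonates it at C3, away from the neopentyl C1, and Eschenmoser's salt gives the Mannich base F3. Methyl iodide gives the ammonium iodide F4, and aqueous NaHCO3 eliminates the amine to give 10.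

**Step 10.** The amine may take a proton from the C11 methyl group instead of C8. Ring B may be silylated and brominated as well. The base equilibration may set off loss of bromide. The fallback masks the ring-B ketone so that hard kinetic enolisation can be used; it sets out from 10 and returns at 15.
- Luche reduction of 10 followed by dilute acid gives the hydroxy enone F5 (C2 epimers, of no consequence).
- LDA (2.2 equiv) in the presence of Me3SiCl gives the bis-silyl compound F6 by kinetic α′-deprotonation.
- NBS and a mildly acidic work-up give the bromo enone alcohol F7.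
- MnO2 oxidises the only, allylic, alcohol to the bromo methylene diketone F8, in which C2 is trigonal again, and C8 is equilibrated at this stage.
- t-BuOOH/DBU gives the bromo spiro-epoxide F9.
- Me3SiCl with catalytic Bu4NCl opens the epoxide at CH2 to give 15 directly.

**Step 11.** Enolisation may go toward C8, or the β,γ-enone may slip back into conjugation during protonation or isolation. The fallback never lets the free β,γ-enone build up; it sets out from 15 and returns at 18. Isopropenyl acetate/p-TsOH under equilibrating conditions converts 15 into the linear dienol acetate F10. NaBH4 in aqueous ethanol/THF at 0 °C cleaves the enol ester, the dienolate is protonated kinetically at C10, and the ketone so formed is reduced at once. This is the classical enone-to-homoallylic-alcohol sequence of steroid chemistry, and it gives 18.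

**Further compounds**
F1 | step 7 | 7,7-(ethylenedioxy)-5,9,9-trimethyl-2-vinylspiro[3.5]non-5-en-2-ol, OH cis to CMe2 | CC1=CC2(OCCO2)CC(C)(C)[C@]13C[C@](O)(C=C)C3
F2 | step 7 | (6S)-9,9-(ethylenedioxy)-7,7,11-trimethylspiro[5.5]undec-10-en-2-one | CC1=CC2(OCCO2)CC(C)(C)[C@@]13CCCC(=O)C3
F3 | step 7 | (6S)-3-[(dimethylamino)methyl]-9,9-(ethylenedioxy)-7,7,11-trimethylspiro[5.5]undec-10-en-2-one (C3 epimers) | CC1=CC2(OCCO2)CC(C)(C)[C@@]13CCC(CN(C)C)C(=O)C3
F4 | step 7 | trimethylammonium iodide of F3 | CC1=CC2(OCCO2)CC(C)(C)[C@@]13CCC(C[N+](C)(C)C)C(=O)C3.[I-]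
F5 | step 10 | (6S)-2-hydroxy-7,7,11-trimethyl-3-methylidenespiro[5.5]undec-10-en-9-one (C2 epimers) | CC1=CC(=O)CC(C)(C)[C@@]12CCC(=C)C(O)C2
F6 | step 10 | (6R)-7,7,11-trimethyl-3-methylidene-2,9-bis(trimethylsilyloxy)spiro[5.5]undeca-8,10-diene (C2 epimers) | CC1=CC(O[Si](C)(C)C)=CC(C)(C)[C@@]12CCC(=C)C(O[Si](C)(C)C)C2
F7 | step 10 | (6R,8R)-8-bromo-2-hydroxy-7,7,11-trimethyl-3-methylidenespiro[5.5]undec-10-en-9-one (C2 epimers) | CC1=CC(=O)[C@H](Br)C(C)(C)[C@@]12CCC(=C)C(O)C2
F8 | step 10 | (6R,8R)-8-bromo-7,7,11-trimethyl-3-methylidenespiro[5.5]undec-10-ene-2,9-dione | CC1=CC(=O)[C@H](Br)C(C)(C)[C@@]12CCC(=C)C(=O)C2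
F9 | step 10 | (3R,6R,8R)-8-bromo-7,7,11-trimethylspiro[5.5]undec-10-ene-2,9-dione 3-spiro-oxirane | CC1=CC(=O)[C@H](Br)C(C)(C)[C@@]12CC[C@@]3(CO3)C(=O)C2
F10 | step 11 | (3S,6R,8R)-9-acetoxy-8-bromo-3-(chloromethyl)-7,7-dimethyl-11-methylidene-3-(trimethylsilyloxy)spiro[5.5]undec-9-en-2-one | C=C1C=C(OC(C)=O)[C@H](Br)C(C)(C)[C@@]12CC[C@@](O[Si](C)(C)C)(CCl)C(=O)C2
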